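A direct plan would set the benzylic centre by a sparteine-mediated carbamate lithiation–borylation–oxidation sequence to give carbinol A1, acylate A1 to the but-2-ynoate A2, convert A2 by hydroalumination and in-situ hydroxymethylation, and finish by acylating the new primary hydroxyl with an activated angeloyl donor. Its weakest steps would be:
- the lithiation–borylation–oxidation, because it would need a stoichiometric, scarce chiral diamine, cryogenic organolithium chemistry and three operations for one simple secondary carbinol;
- the hydroalumination–hydroxymethylation, because an aluminium hydride would act beside a benzylic ester, a gaseous one-carbon electrophile would be needed, and the alkene geometry would rest on a configurationally labile alkenyl–aluminium bond;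
- the final acylation, because an activated angeloyl group tends to drift to the E isomer and the coupling would be slow once the nucleophilic catalyst is left out.

The route disconnects the central ester carbonyl (C1 of the but-2-enoate) from both neighbours: that carbon comes from CO. One palladium-catalysed alkoxycarbonylation would join (Z)-2-iodobut-2-enyl angelate, CO and the (S)-carbinol, forming the C2–C1 and C1–O bonds and carrying the C2=C3 geometry over with retention. That geometry is the thermodynamic one of α-iodocrotonaldehyde (CH3 anti to CHO); once CHO has become the CH2O arm and iodine the carboxyl, it is the contra-thermodynamic Z enoate. The carbinol comes from a catalytic asymmetric ethylation at 0 °C, and the angelate is introduced by O-alkylation of free angelic acid, so no stoichiometric chiral base, no organoaluminium step and no activated angeloyl species remain.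

Key step: step 5

Remark: the SMILES is read as S at the benzylic carbon and Z for both trisubstituted alkenes (each β-methyl cis to its own carbonyl); angelic acid is taken as a commercial starting material.

Step 1
Reactants: 1 (E)-but-2-enal (crotonaldehyde)
Product: 3 (Z)-2-iodobut-2-enal, via β-pyridinium α-iodo aldehyde 2 (not isolated)
Conditions: I2, K2CO3, DMAP (20 mol %), THF/H2O 1:1, rt; aq. Na2S2O3 work-up
Reagents that add atoms: iodine (II)
Why: Amine-catalysed α-iodination of an enal (Morita–Baylis–Hillman-type addition–iodination–elimination): DMAP adds to C3, the enolate is iodinated at C2, and E1cB loss of DMAP from 2 should give the α-iodo enal as its thermodynamically preferred Z isomer, with CH3 anti to the formyl group and cis to iodine.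

Step 2
Reactants: 3 (Z)-2-iodobut-2-enal
Product: 4 (Z)-2-iodobut-2-en-1-ol
Conditions: NaBH4, THF/H2O 9:1, 0 °C
Reagents that add atoms: none
Why: Borohydride 1,2-reduction of the aldehyde leaves the C=C and C–I bonds untouched, so the Z geometry (CH3 cis to iodine) should be carried into the allylic alcohol.

Step 3
Reactants: 4 (Z)-2-iodobut-2-en-1-ol; 5 angelic acid [(Z)-2-methylbut-2-enoic acid]
Product: 7 (Z)-2-iodobut-2-en-1-yl (Z)-2-methylbut-2-enoate, via alkoxyphosphonium angelate 6 (not isolated)
Conditions: PPh3, DIAD, THF, 0 °C → rt
Reagents that add atoms: none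
Why: Mitsunobu esterification activates the alcohol as alkoxyphosphonium salt 6, which angelate displaces at the primary allylic carbon (SN2), so angelic acid acts only as an O-nucleophile, is never made into an acylating agent and should keep its Z geometry, while the alkenyl iodide is inert.

Step 4
Reactants: 8 3,4,5-trimethoxybenzaldehyde; 9 diethylzinc
Product: 11 (S)-1-(3,4,5-trimethoxyphenyl)propan-1-ol, via ethylzinc alkoxide 10 (not isolated)
Conditions: (−)-DAIB [(2S)-3-exo-(dimethylamino)isoborneol] (5 mol %), toluene/hexane, 0 °C; aq. NH4Cl
Reagents that add atoms: none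
Why: Amino alcohol-catalysed enantioselective addition of diethylzinc to an aryl aldehyde: the zinc aminoalkoxide formed from (−)-DAIB organises aldehyde and Et2Zn in a dinuclear zinc transition state and delivers ethyl to the Si face, which should set the S configuration at the benzylic carbon under ligand control.

Step 5
Reactants: 7 (Z)-2-iodobut-2-en-1-yl (Z)-2-methylbut-2-enoate; 11 (S)-1-(3,4,5-trimethoxyphenyl)propan-1-ol; 12 carbon monoxide
Product: 15 (S)-1-(3,4,5-trimethoxyphenyl)propyl (Z)-2-{[(Z)-2-methylbut-2-enoyl]oxymethyl}but-2-enoate (CNP0198521.1), via alkenylpalladium iodide 13 (not isolated), via acylpalladium iodide 14 (not isolated)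
Conditions: PdCl2(PPh3)2 (5 mol %), CO (1 atm), iPr2NEt, 4 Å MS, DMF, 50 °C; 7 (1.5 equiv) relative to 11
Reagents that add atoms: none
Why: Palladium-catalysed alkoxycarbonylation of an alkenyl iodide (Heck carbonylation): zerovalent palladium inserts into the vinylic C–I bond of 7 with retention to give 13, CO inserts to give the acyl complex of divalent palladium 14, and base-assisted alcoholysis by the O–H of 11 releases 15 and zerovalent palladium, so the C2–C1 and C1–O bonds of the central enoate are made in one operation. No ring is closed and no stereocentre is created: 11 reacts only at its O–H bond and keeps the S configuration, and the geometry of 7 (CH3 cis to iodine) is transferred unchanged because oxidative addition at sp2 carbon and migratory insertion are stereoretentive, which places CH3 cis to the new ester carbonyl. The step needs chemoselectivity for the C–I bond over the allylic angelate C–O bonds of 7 and 15; this should be secured by the much faster oxidative addition to the alkenyl iodide, by keeping 7 in excess so that zerovalent palladium does not accumulate beside the product, and by CO saturation, under which insertion should outrun β-acyloxy elimination of 13 (which would have to form a strained allene). A hindered, non-nucleophilic amine and the absence of DMAP should prevent SN2′ addition–elimination at the 2-(acyloxymethyl)acrylate unit and hence Z→E drift of either alkene.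

Compound list
1 | (E)-but-2-enal (crotonaldehyde) | C/C=C/C=O | starting material
2 | 3-[4-(dimethylamino)pyridin-1-ium-1-yl]-2-iodobutanal iodide | CC(C(I)C=O)[n+]1ccc(N(C)C)cc1.[I-] | intermediate
3 | (Z)-2-iodobut-2-enal | C/C=C(\I)C=O | intermediate
4 | (Z)-2-iodobut-2-en-1-ol | C/C=C(\I)CO | intermediate
5 | angelic acid [(Z)-2-methylbut-2-enoic acid] | C/C=C(/C)C(=O)O | starting material
6 | [(Z)-(2-iodobut-2-en-1-yl)oxy]triphenylphosphonium (Z)-2-methylbut-2-enoate | C/C=C(\I)CO[P+](c1ccccc1)(c1ccccc1)c1ccccc1.C/C=C(/C)C(=O)[O-] | intermediate
7 | (Z)-2-iodobut-2-en-1-yl (Z)-2-methylbut-2-enoate [(Z)-2-iodobut-2-enyl angelate] | C/C=C(/C)C(=O)OC/C(I)=C/C | intermediate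
8 | 3,4,5-trimethoxybenzaldehyde | COc1cc(C=O)cc(OC)c1OC | starting material
9 | diethylzinc | CC[Zn]CC | starting material
10 | ethylzinc (S)-1-(3,4,5-trimethoxyphenyl)propan-1-olate | CC[C@H](O[Zn]CC)c1cc(OC)c(OC)c(OC)c1 | intermediate
11 | (S)-1-(3,4,5-trimethoxyphenyl)propan-1-ol | CC[C@H](O)c1cc(OC)c(OC)c(OC)c1 | intermediate
12 | carbon monoxide | [C-]#[O+] | starting material
13 | iodo[(Z)-1-{[(Z)-2-methylbut-2-enoyl]oxymethyl}prop-1-en-1-yl]palladium (two PPh3 ligands not drawn) | C/C=C(/C)C(=O)OC/C([Pd]I)=C/C | intermediate
14 | iodo[(Z)-2-{[(Z)-2-methylbut-2-enoyl]oxymethyl}but-2-enoyl]palladium (two PPh3 ligands not drawn) | C/C=C(/C)C(=O)OC/C(=C/C)C(=O)[Pd]I | intermediate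
15 | (S)-1-(3,4,5-trimethoxyphenyl)propyl (Z)-2-{[(Z)-2-methylbut-2-enoyl]oxymethyl}but-2-enoate | C/C=C(/C)C(=O)OC/C(=C/C)C(=O)O[C@@H](CC)c1cc(OC)c(OC)c(OC)c1 | target

Total step count: 5. Longest linear sequence: 4 (steps 1, 2, 3 and 5); step 4 is a one-step branch.

Steps most likely to fail

Step 5. Zerovalent palladium may ionise an allylic angelate, the alkenylpalladium species may lose the β-acyloxy group, or the acylpalladium may be captured too slowly by a secondary alcohol used without excess. The fallback would set out from 4 and come back at 15, adding the angelate only after the carbonylation. Silylation (TBSCl, imidazole, CH2Cl2) would give (Z)-tert-butyl[(2-iodobut-2-en-1-yl)oxy]dimethylsilane F1. Carbonylation of F1 under the conditions of step 5, now with 11 in threefold excess and no allylic ester in the flask, would give (S)-1-(3,4,5-trimethoxyphenyl)propyl (Z)-2-{[(tert-butyldimethylsilyl)oxy]methyl}but-2-enoate F2. HF·pyridine in THF at 0 °C would free (S)-1-(3,4,5-trimethoxyphenyl)propyl (Z)-2-(hydroxymethyl)but-2-enoate F3, and Mitsunobu esterification of F3 with 5 (PPh3, DIAD, THF, 0 °C) would deliver 15.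

Step 3. The angelate geometry may erode, or SN2′ capture may compete, during the redox condensation. The fallback would set out from 4 and come back at 7 by a two-stage halide displacement without any phosphine–azodicarboxylate reagent. PBr3 (Et2O, 0 °C) would give (Z)-1-bromo-2-iodobut-2-ene F4, and SN2 displacement of its allylic bromide by caesium angelate (5, Cs2CO3, DMF, rt) would give 7.

Step 4. Enantioselectivity may fall short because uncatalysed ethyl transfer to the aldehyde competes with the ligand-bound pathway. The fallback would set out from 8 and come back at 11, setting the centre by C=O reduction instead of C–C bond formation. EtMgBr (THF, 0 °C) would give racemic 1-(3,4,5-trimethoxyphenyl)propan-1-ol F5, MnO2 (CH2Cl2, rt) would oxidise it to 1-(3,4,5-trimethoxyphenyl)propan-1-one F6, and asymmetric transfer hydrogenation with RuCl[(S,S)-TsDPEN](p-cymene) in HCO2H/Et3N should return 11 by hydride delivery to the Re face of the ketone.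

Further compounds
F1 | step 5 | (Z)-tert-butyl[(2-iodobut-2-en-1-yl)oxy]dimethylsilane | C/C=C(\I)CO[Si](C)(C)C(C)(C)C
F2 | step 5 | (S)-1-(3,4,5-trimethoxyphenyl)propyl (Z)-2-{[(tert-butyldimethylsilyl)oxy]methyl}but-2-enoate | C/C=C(/CO[Si](C)(C)C(C)(C)C)C(=O)O[C@@H](CC)c1cc(OC)c(OC)c(OC)c1
F3 | step 5 | (S)-1-(3,4,5-trimethoxyphenyl)propyl (Z)-2-(hydroxymethyl)but-2-enoate | C/C=C(/CO)C(=O)O[C@@H](CC)c1cc(OC)c(OC)c(OC)c1
F4 | step 3 | (Z)-1-bromo-2-iodobut-2-ene | C/C=C(\I)CBr
F5 | step 4 | rac-1-(3,4,5-trimethoxyphenyl)propan-1-ol | CCC(O)c1cc(OC)c(OC)c(OC)c1
F6 | step 4 | 1-(3,4,5-trimethoxyphenyl)propan-1-one | CCC(=O)c1cc(OC)c(OC)c(OC)c1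
A1 | direct plan | (S)-1-(3,4,5-trimethoxyphenyl)propan-1-ol | CC[C@H](O)c1cc(OC)c(OC)c(OC)c1
A2 | direct plan | (S)-1-(3,4,5-trimethoxyphenyl)propyl but-2-ynoate | CC#CC(=O)O[C@@H](CC)c1cc(OC)c(OC)c(OC)c1
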